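## Analysis of the target

Target 14 is 7-hydroxy-3,5,6,8-tetramethoxy-2-(4-methoxyphenyl)-4H-chromen-4-one, a flavone: benzo ring A and 4-pyranone ring C are fused across C4a–C8a, and ring B, a 4-methoxyphenyl group, sits on C2. There is no stereocentre, so the whole problem is one of regiochemistry. Ring A is hexasubstituted and carries four contiguous oxygens at C5, C6, C7 and C8, of which only the one at C7 is a free phenol; C3 carries a fifth methoxyl. The sensitive points are the very electron-rich ring A, the pyranone ring, which strong nucleophiles can open at C2, and the single phenol that has to stay free among five methyl ethers. The difficulty lies in placing six different substituents on one benzene ring and in telling O7 apart from O5, O6 and O8. The plan rests on this feature: O1 (on C8a), O5 and O7 lie on alternate carbons around C4a, which bears the acyl carbon C4. That is the oxygen pattern of an acetate-derived acylphloroglucinol, with C4–C3–C2–aryl as the starter end of the chain. The two remaining oxygens, at C6 and C8, are both methoxyls on the two nucleophilic CH positions of such a ring, so they can be added later as an identical pair. O5 differs from O7 through its hydrogen bond to the C4 carbonyl.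

## Retrosynthetic reasoning

**14 to 13.** The O7–benzyl bond is cut last. A benzyl group on O7 is the only protecting group in the route, and its hydrogenolysis touches neither the methyl ethers nor the tetrasubstituted C2=C3 bond of ring C.

**13 to 12 to 11.** The O5–methyl bond and then the O7–benzyl bond are cut, leading back to the 5,7-diol 11. The order is dictated by the substrate: the C5 hydroxyl is held in a hydrogen bond to the C4 carbonyl and reacts only under forcing conditions, whereas the C7 hydroxyl, para to that carbonyl, is free and the more acidic. Benzylation therefore goes to O7 first, after which O5 can be methylated without ambiguity.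

**11 to 10 to 9.** The C6–O and C8–O bonds are traced back to C–Br bonds in dibromide 10 and then to C–H bonds in the 5,7-dihydroxyflavone 9. C6 and C8 are the only free positions of ring A, each ortho and para to the two phenols, so halogenation needs no regiocontrol. Both receive the same methoxyl, so they never have to be told apart. The forward reactions are a double bromination and a copper-mediated double methoxylation.

**9 to 6 (through 7 and 8).** This is the central disconnection. Cutting O1–C2 opens ring C to the acylphloroglucinol 8. Cutting the bond from C4a to the neighbouring ring carbon (C5 or C8a, which are equivalent at that stage) unravels ring A to the linear triketo ester 7. The chain is stored as the 2-pyranone 6. The cut is made here because the alternate oxygens of ring A are exactly the carbonyls of a poly-β-carbonyl chain, and both closures are six-membered. The forward reaction must fold the chain in the Claisen sense rather than the aldol sense, and a phenol of 8 must then displace the C2 methoxyl.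

**6 to 4 and 5.** The C4–C4a bond is cut. Pyranone 5 supplies all six carbons of ring A, its methyl group becoming C4a, together with the future C7 oxygen. Ester 4 supplies C4, C3, C2 and ring B. In 4 the C2 carbonyl is masked as a methyl enol ether. The mask removes every enolisable hydrogen from this fragment, so 4 can only act as the acyl donor, and it leaves a leaving group on C2 for the later ring C closure.

**4 to 3 to 1 and 2.** The enol O–methyl bond is cut back to keto ester 3, and the C2–C3 bond is cut back to ester 1 and acid chloride 2. The C3 methoxyl is bought with 1 and the ring B methoxyl with 2, so neither needs a step of its own.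

## Alternatives that were turned down

**Alternative 1: carbene-catalysed benzoin closure of C3–C4.**
- Disconnection: the C3–C4 bond is cut at the flavanonol oxidation level. This leads to the dialdehyde A2, 2-[3-(benzyloxy)-6-formyl-2,4,5-trimethoxyphenoxy]-2-(4-methoxyphenyl)acetaldehyde, in which ring A and the O1–C2 ether are already in place.
- Forward key step: an N-heterocyclic carbene adds to the aromatic aldehyde, the acyl anion equivalent attacks the aliphatic aldehyde, and the intramolecular crossed benzoin gives the 3-hydroxychroman-4-one A1 (racemic, both diastereomers).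
- For it: the closure is catalytic and mild, and the C3 oxygen arrives with the new bond. All four ring A oxygens, with O7 already marked by benzyl, are fixed before ring C closes. On this point it is stronger than the chosen route, which spends five steps after its key step on ring A.
- Against it:
  - A2 presupposes a hexasubstituted benzaldehyde with four differentiated oxygens, so the real problem of the target is only moved into the starting material.
  - The α-aryl-α-aryloxy aldehyde of A2 enolises and self-condenses readily.
  - The carbene should add faster to the unhindered aliphatic aldehyde than to the electron-rich benzaldehyde with two ortho substituents. Benzoin closure in the reverse sense and intermolecular coupling therefore compete.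
  - A1 is two hydrogens too reduced. It still needs dehydrogenation across C2–C3, methylation of the C3 hydroxyl and debenzylation, and its two stereocentres are made only to be destroyed.
- Comparison: the chosen route reaches the flavone oxidation level, with the C3 methoxyl in place, directly in its key step from three cheap building blocks. It pays for this with a linear end game.

**Alternative 2: ring A from a squarate by cyclobutenone ring expansion.**
- Disconnection: the C8–C8a bond, and with it the whole of ring A, is cut back to the cyclobutenone A4. A4 would come from the C5-metallated form of bromopyranone A6 and dibenzyl squarate A5.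
- Forward key step: heating A4 opens the four-membered ring by 4π electrocyclic opening. The ketene carbon closes in a 6π sense onto the C6–H carbon of the pyranone (next to O1), and tautomerisation gives the hydroquinone A3.
- For it: it is the most convergent plan. Ring C with its C3 methoxyl and ring B is made separately, ring A appears with all four oxygens in one reagent-free step, and the ring fusion regiochemistry is fixed by connectivity. On convergence and on the oxidation level of ring A it is stronger than the chosen route.
- Against it:
  - A3 carries the wrong differentiation: O5 and O8 are free and O6 and O7 are both benzylated, while the target needs O7 alone free. After methylation at O5 and O8 and debenzylation, the 6,7-diol would have to be methylated at O6 only, but O7, para to the carbonyl, is the more acidic and nucleophilic oxygen.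
  - An unsymmetrical squarate would need discrimination between two nearly identical carbonyls in the addition.
  - Metallating A6 next to the pyranone carbonyl invites ring opening.
  - A3 is an air-sensitive hydroquinone.
- Comparison: the chosen route lets innate reactivity make the distinctions, with C6 and C8 identical and O5 chelated while O7 is free. Counting the synthesis of A6 and the adjustment steps, the squarate route is no shorter.

**Alternative 3: carbonylative alkyne annulation with carbon monoxide as C4.**
- Disconnection: C4a–C4, C4–C3 and O1–C2 are cut, giving iodophenol A8, alkyne A9 and carbon monoxide A10.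
- Forward key step: zerovalent palladium inserts into the C–I bond of A8, A10 inserts, and the acylpalladium species couples with A9. The phenol then adds to the triple bond in a 6-endo-dig closure to give flavone A7.
- For it: three bonds form in one flask under catalysis, from three components. It is the most step-economical way to form ring C, and on convergence it is stronger than the chosen route.
- Against it:
  - A7 has hydrogen at C3. The C3 methoxyl would have to be put in afterwards by oxidising the C3–H bond of a penta-alkoxyflavone, then methylating, then debenzylating. That is three steps, and the first is weak.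
  - Oxidative addition into a very electron-rich aryl iodide with two ortho substituents is slow.
  - Coupling without uptake of A10 followed by closure to a furan ring, and 5-exo-dig closure after uptake, both compete with the flavone-forming path.
  - A8 is again a hexasubstituted benzene that needs its own long synthesis.
- Comparison: the chosen route brings the C3 methoxyl in with 1 and builds ring A from the commodity pyranone 5. It gives up convergence for that.

Key step: step 4

Assumption: the tetrasubstituted enol ether double bond of 4, 6, 7 and 8 is drawn Z (the two methoxyls cis); any E isomer formed alongside is carried through unchanged, because this geometry is lost in the ring C closure.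

## Route

Step 1
Reactants: 1 methyl methoxyacetate; 2 4-methoxybenzoyl chloride
Product: 3 methyl 2-methoxy-3-(4-methoxyphenyl)-3-oxopropanoate (racemic)
Conditions: 1 (2.0 equiv), LiN(iPr)2 (2.1 equiv), THF, −78 °C; then 2 (1.0 equiv), −78 to 0 °C; 1 M HCl
Reagents that add atoms: none
Why: Crossed Claisen acylation of a lithium ester enolate by an acid chloride that has no α-hydrogen; the second equivalent of enolate deprotonates the more acidic β-keto ester as it forms and so prevents a second acylation. The C2 stereocentre forms racemic and disappears in step 2.

Step 2
Reactants: 3 methyl 2-methoxy-3-(4-methoxyphenyl)-3-oxopropanoate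
Product: 4 methyl (Z)-2,3-dimethoxy-3-(4-methoxyphenyl)prop-2-enoate
Conditions: KOtBu (1.05 equiv), 18-crown-6, THF, 0 °C; then Me2SO4, 0 °C to rt
Reagents that add atoms: dimethyl sulfate, COS(=O)(=O)OC
Why: Enolate O-alkylation: the crown-separated potassium enolate of a β-keto ester should react with the hard sulfate electrophile at oxygen, and C-methylation would have to build a quaternary carbon that already bears a methoxyl. The dissociated enolate should give mainly the Z isomer drawn; either geometry is usable.

Step 3
Reactants: 4 methyl (Z)-2,3-dimethoxy-3-(4-methoxyphenyl)prop-2-enoate; 5 4-hydroxy-6-methyl-2H-pyran-2-one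
Product: 6 6-[(Z)-3,4-dimethoxy-4-(4-methoxyphenyl)-2-oxobut-3-en-1-yl]-4-hydroxy-2H-pyran-2-one
Conditions: 5 (2.0 equiv), LiN(iPr)2 (4.2 equiv), THF, −78 to −20 °C; then 4 (1.0 equiv), −78 to 0 °C; cold 1 M HCl to pH 3
Reagents that add atoms: none
Why: Claisen-type acylation of the dianion of 5 (4-oxide plus the vinylogous carbanion at the C6 methyl), which reacts with esters at the methyl carbon; the excess dianion takes up the acidic methylene proton of 6 as it forms. Ester 4 has no enolisable hydrogen and can only act as the acyl donor; the brief cold acidification should spare the enol ether.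

Step 4
Reactants: 6 6-[(Z)-3,4-dimethoxy-4-(4-methoxyphenyl)-2-oxobut-3-en-1-yl]-4-hydroxy-2H-pyran-2-one
Product: 9 5,7-dihydroxy-3-methoxy-2-(4-methoxyphenyl)-4H-chromen-4-one, via triketo ester 7 (not isolated), via acylphloroglucinol 8 (not isolated)
Conditions: Mg(OMe)2 (6 equiv), MeOH, reflux; then 2 M HCl, 0 °C to rt
Reagents that add atoms: none
Why: Methoxide on magnesium adds to the lactone carbonyl of 6 and opens the 2-pyranone to the triketo ester 7, which is held as a magnesium polyenolate chelate. The doubly activated methylene between the C5 and C7 carbonyls of the chain, the future C4a, attacks the ester carbonyl in a 6-exo-trig Claisen condensation; loss of methoxide and enolisation close ring A and give the 2-acylphloroglucinol 8. One of the two ortho phenoxides of 8 then adds to the β-methoxy enone carbon, the future C2, and methoxide is expelled, a 6-endo-trig addition–elimination that closes ring C. The closest known reactions are the Mg(OMe)2-induced Claisen cyclisation of 6-(2-oxoalkyl)-4-hydroxy-2-pyranones to acylphloroglucinols and the cyclisation of 2-hydroxyaryl β-alkoxyvinyl ketones to chromones; here they are run in one flask, and the acidic work-up should drive any uncyclised 8 on to 9. The step needs Claisen folding to beat aldol folding (C2 of the chain onto the C7 ketone, which would give a resorcylate): the magnesium chelate of the tricarbonyl array favours the Claisen mode, and the C7 carbonyl is a vinylogous ester whose electrophilicity the β-methoxyl lowers. The O1–C2 closure poses no regiochemical question, because the two phenols ortho to the acyl group of 8 are equivalent. No stereocentre is formed, and the enol ether geometry is lost in the addition–elimination.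

Step 5
Reactants: 9 5,7-dihydroxy-3-methoxy-2-(4-methoxyphenyl)-4H-chromen-4-one
Product: 10 6,8-dibromo-5,7-dihydroxy-3-methoxy-2-(4-methoxyphenyl)-4H-chromen-4-one
Conditions: NBS (2.1 equiv), DMF, 0 °C to rt
Reagents that add atoms: N-bromosuccinimide, O=C1CCC(=O)N1Br
Why: Electrophilic aromatic bromination: C6 and C8 are each ortho and para to the two phenols of ring A and far more activated than ring B, which is conjugated to the pyranone; C3 is blocked by its methoxyl.

Step 6
Reactants: 10 6,8-dibromo-5,7-dihydroxy-3-methoxy-2-(4-methoxyphenyl)-4H-chromen-4-one
Product: 11 5,7-dihydroxy-3,6,8-trimethoxy-2-(4-methoxyphenyl)-4H-chromen-4-one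
Conditions: NaOMe (excess), CuBr (0.3 equiv), DMF–MeOH, 110 °C; then 1 M HCl
Reagents that add atoms: sodium methoxide, [Na+].[O-]C
Why: Ullmann-type copper-mediated substitution of aryl bromides by methoxide, a standard way to turn 6,8-dibromo-5,7-dihydroxyflavones into their 6,8-dimethoxy compounds; the substrate reacts as its bis-phenoxide, which shields ring C from nucleophilic opening. Since C6 and C8 receive the same group, any opening and reclosure of ring C through O5 would return the same compound.

Step 7
Reactants: 11 5,7-dihydroxy-3,6,8-trimethoxy-2-(4-methoxyphenyl)-4H-chromen-4-one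
Product: 12 7-(benzyloxy)-5-hydroxy-3,6,8-trimethoxy-2-(4-methoxyphenyl)-4H-chromen-4-one
Conditions: BnBr (1.05 equiv), K2CO3 (1.2 equiv), acetone, rt to 40 °C
Reagents that add atoms: benzyl bromide, BrCc1ccccc1
Why: Williamson etherification with one equivalent of halide: the C7 phenol, para to the carbonyl, is free and the more acidic, while the C5 phenol is tied up in a hydrogen bond to the C4 carbonyl and should stay untouched under mild carbonate conditions.

Step 8
Reactants: 12 7-(benzyloxy)-5-hydroxy-3,6,8-trimethoxy-2-(4-methoxyphenyl)-4H-chromen-4-one
Product: 13 7-(benzyloxy)-3,5,6,8-tetramethoxy-2-(4-methoxyphenyl)-4H-chromen-4-one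
Conditions: Me2SO4 (3 equiv), K2CO3 (excess), acetone, reflux
Reagents that add atoms: dimethyl sulfate, COS(=O)(=O)OC
Why: O-Methylation of the chelated C5 phenol under forcing carbonate conditions, the usual way to methylate a 5-hydroxyflavone once every other phenol is capped.

Step 9
Reactants: 13 7-(benzyloxy)-3,5,6,8-tetramethoxy-2-(4-methoxyphenyl)-4H-chromen-4-one
Product: 14 7-hydroxy-3,5,6,8-tetramethoxy-2-(4-methoxyphenyl)-4H-chromen-4-one
Conditions: H2 (1 atm), 10% Pd/C, EtOAc–MeOH, rt
Reagents that add atoms: none
Why: Catalytic hydrogenolysis of the benzyl ether; aryl methyl ethers are inert, and the tetrasubstituted C2=C3 bond of the pyranone, a vinylogous ester, should not be reduced at atmospheric pressure.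

## Compound list

1 | methyl methoxyacetate | COCC(=O)OC | starting material
2 | 4-methoxybenzoyl chloride | COc1ccc(cc1)C(Cl)=O | starting material
3 | methyl 2-methoxy-3-(4-methoxyphenyl)-3-oxopropanoate (racemic) | COC(=O)C(OC)C(=O)c1ccc(OC)cc1 | intermediate
4 | methyl (Z)-2,3-dimethoxy-3-(4-methoxyphenyl)prop-2-enoate | COc1ccc(cc1)/C(OC)=C(/OC)C(=O)OC | intermediate
5 | 4-hydroxy-6-methyl-2H-pyran-2-one | Cc1cc(O)cc(=O)o1 | starting material
6 | 6-[(Z)-3,4-dimethoxy-4-(4-methoxyphenyl)-2-oxobut-3-en-1-yl]-4-hydroxy-2H-pyran-2-one | COc1ccc(cc1)/C(OC)=C(/OC)C(=O)Cc1cc(O)cc(=O)o1 | intermediate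
7 | methyl (Z)-8,9-dimethoxy-9-(4-methoxyphenyl)-3,5,7-trioxonon-8-enoate (triketo ester, not isolated) | COc1ccc(cc1)/C(OC)=C(/OC)C(=O)CC(=O)CC(=O)CC(=O)OC | intermediate
8 | (Z)-2,3-dimethoxy-3-(4-methoxyphenyl)-1-(2,4,6-trihydroxyphenyl)prop-2-en-1-one (acylphloroglucinol, not isolated) | COc1ccc(cc1)/C(OC)=C(/OC)C(=O)c1c(O)cc(O)cc1O | intermediate
9 | 5,7-dihydroxy-3-methoxy-2-(4-methoxyphenyl)-4H-chromen-4-one | COc1ccc(-c2oc3cc(O)cc(O)c3c(=O)c2OC)cc1 | intermediate
10 | 6,8-dibromo-5,7-dihydroxy-3-methoxy-2-(4-methoxyphenyl)-4H-chromen-4-one | COc1ccc(-c2oc3c(Br)c(O)c(Br)c(O)c3c(=O)c2OC)cc1 | intermediate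
11 | 5,7-dihydroxy-3,6,8-trimethoxy-2-(4-methoxyphenyl)-4H-chromen-4-one | COc1ccc(-c2oc3c(OC)c(O)c(OC)c(O)c3c(=O)c2OC)cc1 | intermediate
12 | 7-(benzyloxy)-5-hydroxy-3,6,8-trimethoxy-2-(4-methoxyphenyl)-4H-chromen-4-one | COc1ccc(-c2oc3c(OC)c(OCc4ccccc4)c(OC)c(O)c3c(=O)c2OC)cc1 | intermediate
13 | 7-(benzyloxy)-3,5,6,8-tetramethoxy-2-(4-methoxyphenyl)-4H-chromen-4-one | COc1ccc(-c2oc3c(OC)c(OCc4ccccc4)c(OC)c(OC)c3c(=O)c2OC)cc1 | intermediate
14 | 7-hydroxy-3,5,6,8-tetramethoxy-2-(4-methoxyphenyl)-4H-chromen-4-one | COc1ccc(-c2oc3c(OC)c(O)c(OC)c(OC)c3c(=O)c2OC)cc1 | target

## Step count and least certain steps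

Total: 9 steps. Longest linear sequence: 9 steps (from 1 and 2 to 14); pyranone 5 enters at step 3.

**Step 4 (key step).** The chain may fold in the aldol sense instead of the Claisen sense. The alkoxide may fragment the opened poly-carbonyl chain by retro-Claisen cleavage. The lactone of the 4-oxido pyranone may resist opening. Stalling before ring C closure is the least serious of these, since the acid work-up should finish it. Fallback: ring A is bought instead of folded. Setting out from keto ester 3, a Mentzer-type thermal condensation with commercial phloroglucinol (neat or in diphenyl ether, about 240 °C) acylates the phenol through the acylketene formed by loss of the ester alcohol, and dehydration closes ring C. This returns to the route at 9, and steps 2 and 3 are not needed. No new isolable compound lies on this path (F0).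

**Step 3.** The ester carbonyl of 4 is deactivated by the push–pull enol ether and flanked by a tetrasubstituted alkene, so addition of the dianion may be slow. Proton transfer and addition–elimination at the β-carbon with loss of its methoxyl may then take over. Fallback: the acyl donor is replaced by an aldehyde and the ketone is made by oxidation. Setting out from 4, reduction with iBu2AlH (CH2Cl2, −78 °C) gives (Z)-2,3-dimethoxy-3-(4-methoxyphenyl)prop-2-en-1-ol F1. MnO2 (CH2Cl2, rt) gives (Z)-2,3-dimethoxy-3-(4-methoxyphenyl)prop-2-enal F2. Aldol addition of the dianion of 5 (LiN(iPr)2, THF, −78 °C) gives 4-hydroxy-6-[(Z)-2-hydroxy-3,4-dimethoxy-4-(4-methoxyphenyl)but-3-en-1-yl]-2H-pyran-2-one F3 (racemic). Oxidation of the allylic alcohol with 2-iodoxybenzoic acid (DMSO, rt) returns to the route at 6.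

**Step 2.** Methylation at carbon instead of oxygen would give a quaternary keto ester that cannot be carried on, and the ratio of the two modes depends on ion pairing. Fallback: the enol ether is made through the carbonyl group and not through the enolate. Setting out from 3, HC(OMe)3 with catalytic TsOH in MeOH at reflux gives the dimethyl ketal methyl 2,3,3-trimethoxy-3-(4-methoxyphenyl)propanoate F4 (racemic). Elimination of one methoxyl with Me3SiOTf and iPr2NEt (CH2Cl2, −20 °C to rt) returns to the route at 4.

**Step 6.** Reductive loss of bromine may compete with substitution on the electron-rich bis-phenoxide. The second substitution may stall, and hot alkoxide may cleave ring C. Fallback: the phenols are capped first and the C–O bonds are made by palladium catalysis on a neutral substrate. Setting out from 10, BnBr and K2CO3 (acetone, rt) give 7-(benzyloxy)-6,8-dibromo-5-hydroxy-3-methoxy-2-(4-methoxyphenyl)-4H-chromen-4-one F5. Me2SO4 and K2CO3 (acetone, reflux) give 7-(benzyloxy)-6,8-dibromo-3,5-dimethoxy-2-(4-methoxyphenyl)-4H-chromen-4-one F6. Cross-coupling with methanol (Pd2(dba)3 as the zerovalent palladium source, tBuBrettPhos, Cs2CO3, toluene–MeOH, 80 °C) returns to the route at 13, so steps 7 and 8 are not repeated.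

## Further compounds

F0 | step 4 | none | none
F1 | step 3 | (Z)-2,3-dimethoxy-3-(4-methoxyphenyl)prop-2-en-1-ol | COc1ccc(cc1)/C(OC)=C(/OC)CO
F2 | step 3 | (Z)-2,3-dimethoxy-3-(4-methoxyphenyl)prop-2-enal | COc1ccc(cc1)/C(OC)=C(/OC)C=O
F3 | step 3 | 4-hydroxy-6-[(Z)-2-hydroxy-3,4-dimethoxy-4-(4-methoxyphenyl)but-3-en-1-yl]-2H-pyran-2-one (racemic) | COc1ccc(cc1)/C(OC)=C(/OC)C(O)Cc1cc(O)cc(=O)o1
F4 | step 2 | methyl 2,3,3-trimethoxy-3-(4-methoxyphenyl)propanoate (racemic) | COC(=O)C(OC)C(OC)(OC)c1ccc(OC)cc1
F5 | step 6 | 7-(benzyloxy)-6,8-dibromo-5-hydroxy-3-methoxy-2-(4-methoxyphenyl)-4H-chromen-4-one | COc1ccc(-c2oc3c(Br)c(OCc4ccccc4)c(Br)c(O)c3c(=O)c2OC)cc1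
F6 | step 6 | 7-(benzyloxy)-6,8-dibromo-3,5-dimethoxy-2-(4-methoxyphenyl)-4H-chromen-4-one | COc1ccc(-c2oc3c(Br)c(OCc4ccccc4)c(Br)c(OC)c3c(=O)c2OC)cc1
A1 | alternative 1 | 7-(benzyloxy)-3-hydroxy-5,6,8-trimethoxy-2-(4-methoxyphenyl)chroman-4-one (racemic, both diastereomers) | COc1ccc(cc1)C1Oc2c(OC)c(OCc3ccccc3)c(OC)c(OC)c2C(=O)C1O
A2 | alternative 1 | 2-[3-(benzyloxy)-6-formyl-2,4,5-trimethoxyphenoxy]-2-(4-methoxyphenyl)acetaldehyde (racemic) | O=CC(Oc1c(C=O)c(OC)c(OC)c(OCc2ccccc2)c1OC)c1ccc(OC)cc1
A3 | alternative 2 | 6,7-bis(benzyloxy)-5,8-dihydroxy-3-methoxy-2-(4-methoxyphenyl)-4H-chromen-4-one | COc1ccc(-c2oc3c(O)c(OCc4ccccc4)c(OCc4ccccc4)c(O)c3c(=O)c2OC)cc1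
A4 | alternative 2 | 5-[2,3-bis(benzyloxy)-1-hydroxy-4-oxocyclobut-2-en-1-yl]-3-methoxy-2-(4-methoxyphenyl)-4H-pyran-4-one (racemic) | COc1ccc(cc1)-c1occ(c(=O)c1OC)C1(O)C(=O)C(OCc2ccccc2)=C1OCc1ccccc1
A5 | alternative 2 | 3,4-bis(benzyloxy)cyclobut-3-ene-1,2-dione | O=C1C(=O)C(OCc2ccccc2)=C1OCc1ccccc1
A6 | alternative 2 | 5-bromo-3-methoxy-2-(4-methoxyphenyl)-4H-pyran-4-one | COc1ccc(cc1)-c1occ(Br)c(=O)c1OC
A7 | alternative 3 | 7-(benzyloxy)-5,6,8-trimethoxy-2-(4-methoxyphenyl)-4H-chromen-4-one | COc1ccc(-c2cc(=O)c3c(OC)c(OC)c(OCc4ccccc4)c(OC)c3o2)cc1
A8 | alternative 3 | 3-(benzyloxy)-6-iodo-2,4,5-trimethoxyphenol | Oc1c(I)c(OC)c(OC)c(OCc2ccccc2)c1OC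
A9 | alternative 3 | 1-ethynyl-4-methoxybenzene | C#Cc1ccc(OC)cc1
A10 | alternative 3 | carbon monoxide | [C-]#[O+]
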